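**Strategy.** The flavan half is disconnected at C2–C3 and O1–C8a of its pyran ring, and the two halves at the C3(flavone)–C8(flavan) biaryl bond. The key step exploits C2 as an aldehyde-derived carbinol carbon next to ring B and C8a as a fluorine-bearing carbon of ring A. A dialkylzinc, made from 2,4-bis(benzyloxy)-6-fluorostyrene, transfers C3 enantioselectively to 4-(benzyloxy)benzaldehyde, setting (S)-C2, and the zinc alkoxide then displaces the ring A fluoride in the same flask to close the chroman. Regioselective C8 bromination, Negishi coupling with 3-iodo-tri-O-benzylapigenin and global hydrogenolysis complete the route.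

Key step: step 3

Assumption: the C3(flavone)–C8(flavan) biaryl axis carries no descriptor in the target and is taken as not configurationally fixed at room temperature, so only C2 needs stereocontrol.

**Step 1**
Reactants: 1 2,6-difluoro-4-hydroxybenzaldehyde
Product: 3 2,4-bis(benzyloxy)-6-fluorobenzaldehyde, via 4-(benzyloxy)-2,6-difluorobenzaldehyde 2 (not isolated)
Conditions: BnBr, K2CO3, DMF, rt; then BnONa (from BnOH and NaH, 1.05 equiv), −20 °C to rt
Reagents that add atoms: benzyl bromide BrCc1ccccc1; benzyl alcohol OCc1ccccc1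
Why: Williamson O-benzylation first removes the ring-deactivating phenoxide, then one equivalent of benzyloxide displaces one of the two equivalent ortho-fluorides in a formyl-activated SNAr, and the second fluoride stays because the ring now carries two alkoxy donors.

**Step 2**
Reactants: 3 2,4-bis(benzyloxy)-6-fluorobenzaldehyde
Product: 4 1,5-bis(benzyloxy)-2-ethenyl-3-fluorobenzene
Conditions: Ph3PCH3Br, NaN(SiMe3)2, THF, 0 °C; then 3, −78 °C to rt
Reagents that add atoms: methyltriphenylphosphonium bromide C[P+](c1ccccc1)(c1ccccc1)c1ccccc1.[Br-]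
Why: Wittig methylenation, in which the preformed non-stabilised ylide adds to the aldehyde at low temperature far faster than any base or nucleophile could attack the ortho-fluoride, and no stereocentre is formed.

**Step 3**
Reactants: 4 1,5-bis(benzyloxy)-2-ethenyl-3-fluorobenzene; 5 4-(benzyloxy)benzaldehyde
Product: 9 (2S)-5,7-bis(benzyloxy)-2-[4-(benzyloxy)phenyl]chroman, via alkyldiethylborane 6 (not isolated), via dialkylzinc 7 (not isolated), via zinc alkoxide 8 (not isolated)
Conditions: Et2BH (from BH3·SMe2 and Et3B), 0 °C to rt; Et2Zn, 0 °C, then volatiles removed in vacuo; 5 (0.6 equiv), (2S)-(−)-3-exo-(dimethylamino)isoborneol [(−)-DAIB] (10 mol%), toluene, 0 °C to rt; then KOtBu (6 equiv), DMSO, 60 °C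
Reagents that add atoms: none
Why: Et2BH adds anti-Markovnikov to styrene 4, boron–zinc exchange with Et2Zn gives dialkylzinc 7, the chiral zinc aminoalkoxide formed from (−)-DAIB transfers the alkyl group through C3 to the Si face of aldehyde 5 (C2–C3 bond), and KOtBu in DMSO then frees the alkoxide of 8, which displaces fluoride at C8a by addition–elimination (O1–C8a bond). The closest known reaction types are the hydroboration/boron–zinc exchange route to functionalised dialkylzincs, the amino-alcohol-catalysed enantioselective addition of dialkylzincs to aromatic aldehydes, and the intramolecular SNAr of an alkoxide on an aryl fluoride to give a chroman. The pyran ring closes as a six-membered ring by intramolecular SNAr, O1 attacking the sp2 carbon C8a (6-exo with respect to the departing C–F bond). C2 is the only new stereocentre and is set by the catalyst: (2S)-(−)-DAIB gives S alcohols from aromatic aldehydes (as in (S)-1-phenylpropan-1-ol), and the closure does not touch the C2–O1 bond, so S is retained. The step needs chemoselectivity (the C–F bond must survive borane and organozinc, as aryl fluorides do) and regioselectivity in the closure, which is secured because C8a is the only carbon bearing a leaving group and the only one the three-carbon tether reaches, so that even an aryne pathway would converge on 9. The alkoxide must not lose enantiopurity by hydride exchange with free aldehyde, which is secured by using 7 in excess so that 5 is consumed before base is added.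

**Step 4**
Reactants: 9 (2S)-5,7-bis(benzyloxy)-2-[4-(benzyloxy)phenyl]chroman
Product: 10 (2S)-5,7-bis(benzyloxy)-2-[4-(benzyloxy)phenyl]-8-bromochroman
Conditions: N-bromosuccinimide (1.0 equiv), CH2Cl2, −40 °C to 0 °C, dark
Reagents that add atoms: N-bromosuccinimide O=C1CCC(=O)N1Br
Why: Electrophilic aromatic bromination, in which the trioxygenated ring A is far more nucleophilic than ring B and C8, flanked by the ring oxygen O1 and one benzyloxy group, is expected to react before C6, which sits between two freely rotating benzyloxy groups, as in 5,7-di-O-protected flavan-3-ols; C2 is not touched.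

**Step 5**
Reactants: 11 apigenin
Product: 12 5,7-bis(benzyloxy)-2-[4-(benzyloxy)phenyl]-4H-chromen-4-one
Conditions: BnBr (4.5 equiv), K2CO3, Bu4NI (cat.), DMF, 80 °C
Reagents that add atoms: benzyl bromide BrCc1ccccc1
Why: Threefold Williamson ether synthesis, with heating, excess halide and iodide catalysis to alkylate the hydrogen-bonded 5-OH as well.

**Step 6**
Reactants: 12 5,7-bis(benzyloxy)-2-[4-(benzyloxy)phenyl]-4H-chromen-4-one
Product: 14 5,7-bis(benzyloxy)-2-[4-(benzyloxy)phenyl]-3-iodo-4H-chromen-4-one, via 3-lithioflavone 13 (not isolated)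
Conditions: LiN(iPr)2, THF, −78 °C; then I2, −78 °C to 0 °C
Reagents that add atoms: iodine II
Why: Directed lithiation–iodination, in which C3–H is the only vinylic C–H and is acidified by the adjacent carbonyl whose oxygen chelates lithium, so the amide base gives the 3-lithioflavone that iodine converts into the C3 iodide.

**Step 7**
Reactants: 10 (2S)-5,7-bis(benzyloxy)-2-[4-(benzyloxy)phenyl]-8-bromochroman; 14 5,7-bis(benzyloxy)-2-[4-(benzyloxy)phenyl]-3-iodo-4H-chromen-4-one
Product: 17 5,7-bis(benzyloxy)-3-{(2S)-5,7-bis(benzyloxy)-2-[4-(benzyloxy)phenyl]chroman-8-yl}-2-[4-(benzyloxy)phenyl]-4H-chromen-4-one, via aryllithium 15 (not isolated), via arylzinc chloride 16 (not isolated)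
Conditions: n-BuLi, THF, −78 °C; ZnCl2, −78 °C to rt; then 14, Pd2(dba)3 (2.5 mol%), RuPhos (2-dicyclohexylphosphino-2′,6′-diisopropoxybiphenyl, 10 mol%), THF, 65 °C
Reagents that add atoms: none
Why: Bromine–lithium exchange, transmetalation to zinc and Negishi cross-coupling, in which zerovalent palladium inserts readily into the C3–I bond of the α-iodoenone and the bulky dialkylbiarylphosphine allows transmetalation and reductive elimination between two doubly ortho-flanked carbons, while C2 is remote and unaffected.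

**Step 8**
Reactants: 17 hexa-O-benzyl daphnodorin D2
Product: 18 daphnodorin D2
Conditions: H2 (1 atm), Pd(OH)2/C, THF/MeOH, rt
Reagents that add atoms: none
Why: Catalytic hydrogenolysis cleaves all six benzyl aryl ethers, while the tetrasubstituted C2=C3 bond of the flavone and the hindered cyclic C2–O1 bond of the flavan are expected to survive at 1 atm and room temperature, so (S)-C2 is retained.

**Compound list**

1 | 2,6-difluoro-4-hydroxybenzaldehyde | O=Cc1c(F)cc(O)cc1F | starting material
2 | 4-(benzyloxy)-2,6-difluorobenzaldehyde | O=Cc1c(F)cc(OCc2ccccc2)cc1F | intermediate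
3 | 2,4-bis(benzyloxy)-6-fluorobenzaldehyde | O=Cc1c(F)cc(OCc2ccccc2)cc1OCc1ccccc1 | intermediate
4 | 1,5-bis(benzyloxy)-2-ethenyl-3-fluorobenzene | C=Cc1c(F)cc(OCc2ccccc2)cc1OCc1ccccc1 | intermediate
5 | 4-(benzyloxy)benzaldehyde | O=Cc1ccc(OCc2ccccc2)cc1 | starting material
6 | {2-[2,4-bis(benzyloxy)-6-fluorophenyl]ethyl}diethylborane | CCB(CC)CCc1c(F)cc(OCc2ccccc2)cc1OCc1ccccc1 | intermediate
7 | bis{2-[2,4-bis(benzyloxy)-6-fluorophenyl]ethyl}zinc | Fc1cc(OCc2ccccc2)cc(OCc2ccccc2)c1CC[Zn]CCc1c(F)cc(OCc2ccccc2)cc1OCc1ccccc1 | intermediate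
8 | {2-[2,4-bis(benzyloxy)-6-fluorophenyl]ethyl}zinc (1S)-1-[4-(benzyloxy)phenyl]-3-[2,4-bis(benzyloxy)-6-fluorophenyl]propan-1-olate | Fc1cc(OCc2ccccc2)cc(OCc2ccccc2)c1CC[C@H](O[Zn]CCc1c(F)cc(OCc2ccccc2)cc1OCc1ccccc1)c1ccc(OCc2ccccc2)cc1 | intermediate
9 | (2S)-5,7-bis(benzyloxy)-2-[4-(benzyloxy)phenyl]chroman | O(Cc1ccccc1)c1cc(OCc2ccccc2)c2c(c1)O[C@H](c1ccc(OCc3ccccc3)cc1)CC2 | intermediate
10 | (2S)-5,7-bis(benzyloxy)-2-[4-(benzyloxy)phenyl]-8-bromochroman | O(Cc1ccccc1)c1cc(OCc2ccccc2)c2c(c1Br)O[C@H](c1ccc(OCc3ccccc3)cc1)CC2 | intermediate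
11 | apigenin (5,7-dihydroxy-2-(4-hydroxyphenyl)-4H-chromen-4-one) | O=c1cc(-c2ccc(O)cc2)oc2cc(O)cc(O)c12 | starting material
12 | 5,7-bis(benzyloxy)-2-[4-(benzyloxy)phenyl]-4H-chromen-4-one | O=c1cc(-c2ccc(OCc3ccccc3)cc2)oc2cc(OCc3ccccc3)cc(OCc3ccccc3)c12 | intermediate
13 | 5,7-bis(benzyloxy)-2-[4-(benzyloxy)phenyl]-3-lithio-4H-chromen-4-one | O=c1c([Li])c(-c2ccc(OCc3ccccc3)cc2)oc2cc(OCc3ccccc3)cc(OCc3ccccc3)c12 | intermediate
14 | 5,7-bis(benzyloxy)-2-[4-(benzyloxy)phenyl]-3-iodo-4H-chromen-4-one | O=c1c(I)c(-c2ccc(OCc3ccccc3)cc2)oc2cc(OCc3ccccc3)cc(OCc3ccccc3)c12 | intermediate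
15 | (2S)-5,7-bis(benzyloxy)-2-[4-(benzyloxy)phenyl]-8-lithiochroman | O(Cc1ccccc1)c1cc(OCc2ccccc2)c2c(c1[Li])O[C@H](c1ccc(OCc3ccccc3)cc1)CC2 | intermediate
16 | {(2S)-5,7-bis(benzyloxy)-2-[4-(benzyloxy)phenyl]chroman-8-yl}zinc chloride | O(Cc1ccccc1)c1cc(OCc2ccccc2)c2c(c1[Zn]Cl)O[C@H](c1ccc(OCc3ccccc3)cc1)CC2 | intermediate
17 | 5,7-bis(benzyloxy)-3-{(2S)-5,7-bis(benzyloxy)-2-[4-(benzyloxy)phenyl]chroman-8-yl}-2-[4-(benzyloxy)phenyl]-4H-chromen-4-one (hexa-O-benzyl daphnodorin D2) | O=c1c(-c2c(OCc3ccccc3)cc(OCc3ccccc3)c3c2O[C@H](c2ccc(OCc4ccccc4)cc2)CC3)c(-c2ccc(OCc3ccccc3)cc2)oc2cc(OCc3ccccc3)cc(OCc3ccccc3)c12 | intermediate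
18 | daphnodorin D2, 5,7-dihydroxy-3-[(2S)-5,7-dihydroxy-2-(4-hydroxyphenyl)chroman-8-yl]-2-(4-hydroxyphenyl)-4H-chromen-4-one | O=c1c(-c2c(O)cc(O)c3c2O[C@H](c2ccc(O)cc2)CC3)c(-c2ccc(O)cc2)oc2cc(O)cc(O)c12 | target

**Step count and risks**

Total step count: 8. Longest linear sequence: 6 (steps 1, 2, 3, 4, 7, 8).

Steps most likely to fail:

Step 3. What may go wrong: slow or poorly face-selective alkyl transfer from the bulky dialkylzinc, loss of enantiopurity through hydride exchange between alkoxide and aldehyde, or incomplete fluoride displacement by the zinc-bound alkoxide. The fallback sets out from dialkylzinc 7 and comes back at chroman 9, and it moves the stereo-defining event from C–C bond formation to a ketone reduction. Acylation of 7 with 4-(benzyloxy)benzoyl chloride under Pd(PPh3)4 catalysis (Negishi ketone synthesis) forms the C2–C3 bond and gives 1-[4-(benzyloxy)phenyl]-3-[2,4-bis(benzyloxy)-6-fluorophenyl]propan-1-one F1. Corey–Bakshi–Shibata reduction with (R)-2-methyl-CBS-oxazaborolidine [(R)-tetrahydro-1-methyl-3,3-diphenyl-1H,3H-pyrrolo[1,2-c][1,3,2]oxazaborole] and BH3·SMe2 should give (1S)-1-[4-(benzyloxy)phenyl]-3-[2,4-bis(benzyloxy)-6-fluorophenyl]propan-1-ol F2. KOtBu in DMSO at 60 °C then closes the O1–C8a bond by SNAr and delivers 9.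

Step 4. What may go wrong: bromination at C6, or at both C6 and C8, giving regioisomers that are hard to separate. The fallback sets out from zinc alkoxide 8 and comes back at bromide 10; regiochemistry is then dictated by the position of fluorine instead of by arene nucleophilicity. The flask of step 3 is quenched with aqueous NH4Cl before any base is added, which frees the alcohol F2 named above. Lithium 2,2,6,6-tetramethylpiperidide (3 equiv) in THF at −78 °C removes the O–H proton and the ring proton between fluorine and benzyloxy to give the dilithio compound F3. On warming to −30 °C this loses LiF to give the aryne lithium alkoxide F4, whose tethered alkoxide adds at the former C–F carbon to give aryllithium 15. 1,2-Dibromo-1,1,2,2-tetrachloroethane at −78 °C then gives 10 (anionic aryne cyclisation with electrophilic trapping).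

Step 7. What may go wrong: slow transmetalation or reductive elimination between two doubly ortho-flanked carbons, so that protodemetalation of the arylzinc and reductive deiodination take over. The fallback sets out from bromide 10 and comes back at 17; it forms the critical C–C bond at an unhindered methyl ketone and builds the pyranone ring afterwards. Commercial 1-[2,4-bis(benzyloxy)-6-hydroxyphenyl]ethanone is protected with MOMCl/iPr2NEt as 1-[2,4-bis(benzyloxy)-6-(methoxymethoxy)phenyl]ethanone F5. Palladium-catalysed ketone α-arylation of F5 with 10 (Pd2(dba)3, XPhos (2-dicyclohexylphosphino-2′,4′,6′-triisopropylbiphenyl), NaOtBu, toluene, 80 °C) gives the MOM-protected deoxybenzoin F6. HCl in MeOH/THF removes the MOM group to give the 2-hydroxydeoxybenzoin F7. O-Acylation with 4-(benzyloxy)benzoyl chloride in pyridine gives the aryl ester F8. KOH in pyridine induces the Baker–Venkataraman rearrangement to the 1,3-diketone F9, which is not isolated, and cyclodehydration with catalytic TsOH in toluene closes the chromone to 17.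

**Further compounds**

F1 | step 3 | 1-[4-(benzyloxy)phenyl]-3-[2,4-bis(benzyloxy)-6-fluorophenyl]propan-1-one | Fc1cc(OCc2ccccc2)cc(OCc2ccccc2)c1CCC(=O)c1ccc(OCc2ccccc2)cc1
F2 | step 3 | (1S)-1-[4-(benzyloxy)phenyl]-3-[2,4-bis(benzyloxy)-6-fluorophenyl]propan-1-ol | Fc1cc(OCc2ccccc2)cc(OCc2ccccc2)c1CC[C@H](O)c1ccc(OCc2ccccc2)cc1
F3 | step 4 | lithium (1S)-1-[4-(benzyloxy)phenyl]-3-[4,6-bis(benzyloxy)-2-fluoro-3-lithiophenyl]propan-1-olate | [Li]c1c(F)c(CC[C@H](O[Li])c2ccc(OCc3ccccc3)cc2)c(OCc2ccccc2)cc1OCc1ccccc1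
F4 | step 4 | lithium (1S)-1-[4-(benzyloxy)phenyl]-3-[4,6-bis(benzyloxy)-2,3-didehydrophenyl]propan-1-olate (aryne) | C1(CC[C@H](O[Li])c2ccc(OCc3ccccc3)cc2)=C(OCc2ccccc2)C=C(OCc2ccccc2)C#C1
F5 | step 7 | 1-[2,4-bis(benzyloxy)-6-(methoxymethoxy)phenyl]ethanone | CC(=O)c1c(OCOC)cc(OCc2ccccc2)cc1OCc1ccccc1
F6 | step 7 | 1-[2,4-bis(benzyloxy)-6-(methoxymethoxy)phenyl]-2-{(2S)-5,7-bis(benzyloxy)-2-[4-(benzyloxy)phenyl]chroman-8-yl}ethanone | COCOc1cc(OCc2ccccc2)cc(OCc2ccccc2)c1C(=O)Cc1c(OCc2ccccc2)cc(OCc2ccccc2)c2c1O[C@H](c1ccc(OCc3ccccc3)cc1)CC2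
F7 | step 7 | 1-[2,4-bis(benzyloxy)-6-hydroxyphenyl]-2-{(2S)-5,7-bis(benzyloxy)-2-[4-(benzyloxy)phenyl]chroman-8-yl}ethanone | Oc1cc(OCc2ccccc2)cc(OCc2ccccc2)c1C(=O)Cc1c(OCc2ccccc2)cc(OCc2ccccc2)c2c1O[C@H](c1ccc(OCc3ccccc3)cc1)CC2
F8 | step 7 | 3,5-bis(benzyloxy)-2-({(2S)-5,7-bis(benzyloxy)-2-[4-(benzyloxy)phenyl]chroman-8-yl}acetyl)phenyl 4-(benzyloxy)benzoate | O=C(Oc1cc(OCc2ccccc2)cc(OCc2ccccc2)c1C(=O)Cc1c(OCc2ccccc2)cc(OCc2ccccc2)c2c1O[C@H](c1ccc(OCc3ccccc3)cc1)CC2)c1ccc(OCc2ccccc2)cc1
F9 | step 7 | 1-[2,4-bis(benzyloxy)-6-hydroxyphenyl]-2-{(2S)-5,7-bis(benzyloxy)-2-[4-(benzyloxy)phenyl]chroman-8-yl}-3-[4-(benzyloxy)phenyl]propane-1,3-dione | Oc1cc(OCc2ccccc2)cc(OCc2ccccc2)c1C(=O)C(C(=O)c1ccc(OCc2ccccc2)cc1)c1c(OCc2ccccc2)cc(OCc2ccccc2)c2c1O[C@H](c1ccc(OCc3ccccc3)cc1)CC2
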